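**Retrosynthetic overview**

- The target is reached by fluoride desilylation of its 6-O-TBS ether, which comes from a Ferrier carbocyclisation and dehydration of a methyl 2-C-alkyl-3,6-dideoxy-α-D-hex-5-enopyranoside. The bond made is C2–C3 of the cyclohexenone (sugar C6–C1), and the carbocycle is the only ring built, as the pyranose ring opens.
- Feature used: on the cyclohexenone ring the tertiary carbinol C4 (O4 and the chain) and the carbinol C6 (O6) are 1,3-cis across the C5 methylene, with C6 next to the C1 ketone. This is the O2/O4 pattern of a 3-deoxy-D-glucopyranose ring (C4 = sugar C2, C5 = sugar C3, C6 = sugar C4, C1 = sugar C5, C2 = sugar C6, C3 = sugar C1).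
- The enol ether comes from the 6-iodide, this from the 4,6-diol, and this from a β-face Grignard addition of the C17 chain to a 3-deoxy-2-ulose, made from methyl 4,6-O-benzylidene-α-D-glucopyranoside by way of the manno 2,3-epoxide and LiAlH4.
- Chain: (Z)-1-bromoheptadec-10-ene by Appel bromination, Lindlar reduction and alkylation of undec-10-yn-1-ol with 1-bromohexane.

Key step: step 12

Remark: carbocycles are numbered as in the target (C1 ketone, C4 chain-bearing carbinol, C6 oxygenated). The C6 oxygen is carried as a tert-butyldimethylsilyl ether so that its release at the end needs no base beside the enolisable C6 centre. The aldol of step 12 is carried on as crude material.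

**Route**

Step 1
Reactants: 1 methyl 4,6-O-benzylidene-α-D-glucopyranoside
Product: 3 methyl 2,3-anhydro-4,6-O-benzylidene-α-D-mannopyranoside, via 2-O-tosylate 2 (not isolated)
Conditions: NaH, N-tosylimidazole, DMF, rt
Reagents that add atoms: none
Why: O2, the most acidic hydroxyl (next to the anomeric centre), should be sulfonylated selectively, and the O3 alkoxide then displaces the tosylate with inversion at C2 (intramolecular Williamson epoxide closure) to give the β-face manno epoxide.

Step 2
Reactants: 3 methyl 2,3-anhydro-4,6-O-benzylidene-α-D-mannopyranoside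
Product: 4 methyl 4,6-O-benzylidene-3-deoxy-α-D-arabino-hexopyranoside
Conditions: LiAlH4, THF, reflux
Reagents that add atoms: none
Why: Fürst–Plattner trans-diaxial opening of the conformationally locked epoxide should deliver hydride to C3 from the α-face, leaving the (axial) hydroxyl on C2, a centre that is erased in step 3.

Step 3
Reactants: 4 methyl 4,6-O-benzylidene-3-deoxy-α-D-arabino-hexopyranoside
Product: 5 methyl 4,6-O-benzylidene-3-deoxy-α-D-erythro-hexopyranosid-2-ulose
Conditions: Dess–Martin periodinane, CH2Cl2, rt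
Reagents that add atoms: none
Why: Dess–Martin oxidation of the secondary alcohol under near-neutral conditions should spare both acetals and avoid enolisation of the 2-ulose.

Step 4
Reactants: 6 undec-10-yn-1-ol; 7 1-bromohexane
Product: 9 heptadec-10-yn-1-ol, via dilithio alkynolate 8 (not isolated)
Conditions: n-BuLi (2.1 equiv), THF/DMPU, −78 → 0 °C; then 7, 0 °C → rt
Reagents that add atoms: none
Why: Acetylide alkylation: in the O,C-dianion the acetylide carbon is alkylated by the primary bromide in preference to the alkoxide.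

Step 5
Reactants: 9 heptadec-10-yn-1-ol
Product: 10 (Z)-heptadec-10-en-1-ol
Conditions: H2 (1 atm), Pd/CaCO3 poisoned with Pb(OAc)2 (Lindlar catalyst), quinoline, EtOAc, rt
Reagents that add atoms: none
Why: Lindlar semi-hydrogenation adds hydrogen syn on the poisoned palladium surface and so sets the Z-alkene.

Step 6
Reactants: 10 (Z)-heptadec-10-en-1-ol
Product: 11 (Z)-1-bromoheptadec-10-ene
Conditions: CBr4, PPh3, CH2Cl2, 0 °C
Reagents that add atoms: carbon tetrabromide, BrC(Br)(Br)Br
Why: Appel bromination of the primary alcohol proceeds by SN2 on the alkoxyphosphonium ion and should leave the alkene untouched.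

Step 7
Reactants: 5 methyl 4,6-O-benzylidene-3-deoxy-α-D-erythro-hexopyranosid-2-ulose; 11 (Z)-1-bromoheptadec-10-ene
Product: 13 methyl 4,6-O-benzylidene-3-deoxy-2-C-[(Z)-heptadec-10-enyl]-α-D-ribo-hexopyranoside, via Grignard reagent 12 (not isolated)
Conditions: Mg, THF, 40 °C (on 11); then 5, THF, −78 → −20 °C
Reagents that add atoms: none
Why: Grignard addition to the ketone: the axial anomeric methoxyl shields the α-face and is the antiperiplanar polar group in the Felkin–Anh sense, so the nucleophile should enter along the axial β trajectory and place the chain axial and the new tertiary hydroxyl equatorial (gluco sense, C2 R).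

Step 8
Reactants: 13 methyl 4,6-O-benzylidene-3-deoxy-2-C-[(Z)-heptadec-10-enyl]-α-D-ribo-hexopyranoside
Product: 14 methyl 3-deoxy-2-C-[(Z)-heptadec-10-enyl]-α-D-ribo-hexopyranoside
Conditions: CSA (cat.), MeOH/CH2Cl2, rt
Reagents that add atoms: none
Why: Acid-catalysed transacetalisation should remove the benzylidene group as its dimethyl acetal, while the methyl glycoside, the tertiary alcohol and the alkene are inert at room temperature.

Step 9
Reactants: 14 methyl 3-deoxy-2-C-[(Z)-heptadec-10-enyl]-α-D-ribo-hexopyranoside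
Product: 15 methyl 3,6-dideoxy-2-C-[(Z)-heptadec-10-enyl]-6-iodo-α-D-ribo-hexopyranoside
Conditions: PPh3, imidazole, I2 (added last), THF, 0 °C → rt
Reagents that add atoms: iodine, II
Why: Appel-type iodination (PPh3/I2/imidazole) should be selective for the primary hydroxyl, because SN2 on the alkoxyphosphonium ion is far faster at C6 than at the secondary C4 or the tertiary C2.

Step 10
Reactants: 15 methyl 3,6-dideoxy-2-C-[(Z)-heptadec-10-enyl]-6-iodo-α-D-ribo-hexopyranoside
Product: 16 methyl 4-O-(tert-butyldimethylsilyl)-3,6-dideoxy-2-C-[(Z)-heptadec-10-enyl]-6-iodo-α-D-ribo-hexopyranoside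
Conditions: TBSCl, imidazole, DMF, rt
Reagents that add atoms: tert-butyldimethylsilyl chloride, CC(C)(C)[Si](C)(C)Cl
Why: Silylation with TBSCl and imidazole should distinguish the secondary O4 from the hindered tertiary O2.

Step 11
Reactants: 16 methyl 4-O-(tert-butyldimethylsilyl)-3,6-dideoxy-2-C-[(Z)-heptadec-10-enyl]-6-iodo-α-D-ribo-hexopyranoside
Product: 17 methyl 4-O-(tert-butyldimethylsilyl)-3,6-dideoxy-2-C-[(Z)-heptadec-10-enyl]-α-D-erythro-hex-5-enopyranoside
Conditions: DBU, THF, reflux
Reagents that add atoms: none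
Why: E2 dehydroiodination: H5 is the only β-hydrogen, so the elimination can give only the exocyclic 5,6-enol ether.

Step 12
Reactants: 17 methyl 4-O-(tert-butyldimethylsilyl)-3,6-dideoxy-2-C-[(Z)-heptadec-10-enyl]-α-D-erythro-hex-5-enopyranoside
Product: 21 (4R,6S)-6-(tert-butyldimethylsilyloxy)-4-hydroxy-4-[(Z)-heptadec-10-enyl]cyclohex-2-en-1-one, via HgOCOCF3 keto aldehyde 18 (not isolated), via aldol 19 (not isolated), via aldol mesylate 20 (not isolated)
Conditions: Hg(OCOCF3)2 (5 mol %), acetone/H2O (4:1), rt; then crude aldol, MsCl, Et3N, CH2Cl2, 0 °C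
Reagents that add atoms: water, O
Why: Ferrier carbocyclisation: divalent mercury adds to C6 of the electron-rich exocyclic enol ether and water to C5, the hemiketal collapses to the C5 ketone, and the C1 hemiacetal loses methanol to give the α-mercurio keto aldehyde 18. Its mercury enolate should add to the aldehyde in a 6-(enolexo)-exo-trig aldol that forms sugar C6–C1 (C2–C3 of the target), closes the carbocycle and returns Hg(OCOCF3)2 to the cycle. Mesylation of the secondary aldol hydroxyl and E1cB loss of mesylate, the only leaving group β to the ketone, then give the C2=C3 enone, so the carbinol centre made in the aldol is erased and no new stereocentre remains. C4 and C6 come unchanged from sugar C2 and C4: the quaternary C4 cannot epimerise, and C6 should survive the short, cold exposure to Et3N. The selectivity needed is mercuration of the enol ether in preference to the chain Z-alkene, which the far higher nucleophilicity of the enol ether and the catalytic mercury loading should secure; the tertiary hydroxyl should not be mesylated under these conditions.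

Step 13
Reactants: 21 (4R,6S)-6-(tert-butyldimethylsilyloxy)-4-hydroxy-4-[(Z)-heptadec-10-enyl]cyclohex-2-en-1-one
Product: 22 (4R,6S)-4,6-dihydroxy-4-[(Z)-heptadec-10-enyl]cyclohex-2-en-1-one
Conditions: HF·pyridine, pyridine, THF, 0 °C → rt
Reagents that add atoms: none
Why: Fluoride desilylation under buffered, weakly acidic conditions should free O6 without base, so the enolisable C6 centre, the enone and the tertiary allylic carbinol stay as they are.

**Compound list**

1 | methyl 4,6-O-[(R)-benzylidene]-α-D-glucopyranoside | CO[C@H]1O[C@@H]2CO[C@@H](c3ccccc3)O[C@H]2[C@H](O)[C@H]1O | starting material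
2 | methyl 4,6-O-benzylidene-2-O-tosyl-α-D-glucopyranoside | CO[C@H]1O[C@@H]2CO[C@@H](c3ccccc3)O[C@H]2[C@H](O)[C@H]1OS(=O)(=O)c4ccc(C)cc4 | intermediate (not isolated)
3 | methyl 2,3-anhydro-4,6-O-benzylidene-α-D-mannopyranoside | CO[C@H]1O[C@@H]2CO[C@@H](c3ccccc3)O[C@H]2[C@@H]4O[C@H]14 | intermediate
4 | methyl 4,6-O-benzylidene-3-deoxy-α-D-arabino-hexopyranoside | CO[C@H]1O[C@@H]2CO[C@@H](c3ccccc3)O[C@H]2C[C@@H]1O | intermediate
5 | methyl 4,6-O-benzylidene-3-deoxy-α-D-erythro-hexopyranosid-2-ulose | CO[C@H]1O[C@@H]2CO[C@@H](c3ccccc3)O[C@H]2CC1=O | intermediate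
6 | undec-10-yn-1-ol | C#CCCCCCCCCCO | starting material
7 | 1-bromohexane | CCCCCCBr | starting material
8 | dilithium 11-oxidoundec-1-yn-1-ide | [Li+].[Li+].[O-]CCCCCCCCCC#[C-] | intermediate (not isolated)
9 | heptadec-10-yn-1-ol | CCCCCCC#CCCCCCCCCCO | intermediate
10 | (Z)-heptadec-10-en-1-ol | CCCCCC/C=C\CCCCCCCCCO | intermediate
11 | (Z)-1-bromoheptadec-10-ene | CCCCCC/C=C\CCCCCCCCCBr | intermediate
12 | (Z)-heptadec-10-enylmagnesium bromide | CCCCCC/C=C\CCCCCCCCC[Mg]Br | intermediate (not isolated)
13 | methyl 4,6-O-benzylidene-3-deoxy-2-C-[(Z)-heptadec-10-enyl]-α-D-ribo-hexopyranoside (C2 R; chain axial, hydroxyl equatorial) | CO[C@H]1O[C@@H]2CO[C@@H](c3ccccc3)O[C@H]2C[C@]1(O)CCCCCCCCC/C=C\CCCCCC | intermediate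
14 | methyl 3-deoxy-2-C-[(Z)-heptadec-10-enyl]-α-D-ribo-hexopyranoside | CO[C@H]1O[C@H](CO)[C@@H](O)C[C@]1(O)CCCCCCCCC/C=C\CCCCCC | intermediate
15 | methyl 3,6-dideoxy-2-C-[(Z)-heptadec-10-enyl]-6-iodo-α-D-ribo-hexopyranoside | CO[C@H]1O[C@H](CI)[C@@H](O)C[C@]1(O)CCCCCCCCC/C=C\CCCCCC | intermediate
16 | methyl 4-O-(tert-butyldimethylsilyl)-3,6-dideoxy-2-C-[(Z)-heptadec-10-enyl]-6-iodo-α-D-ribo-hexopyranoside | CO[C@H]1O[C@H](CI)[C@@H](O[Si](C)(C)C(C)(C)C)C[C@]1(O)CCCCCCCCC/C=C\CCCCCC | intermediate
17 | methyl 4-O-(tert-butyldimethylsilyl)-3,6-dideoxy-2-C-[(Z)-heptadec-10-enyl]-α-D-erythro-hex-5-enopyranoside (C1 S, C2 R, C4 S) | CO[C@H]1OC(=C)[C@@H](O[Si](C)(C)C(C)(C)C)C[C@]1(O)CCCCCCCCC/C=C\CCCCCC | intermediate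
18 | (2R,4S)-4-(tert-butyldimethylsilyloxy)-2-hydroxy-2-[(Z)-heptadec-10-enyl]-5-oxo-6-(trifluoroacetoxymercurio)hexanal | O=C[C@@](O)(CCCCCCCCC/C=C\CCCCCC)C[C@H](O[Si](C)(C)C(C)(C)C)C(=O)C[Hg]OC(=O)C(F)(F)F | intermediate (not isolated)
19 | (4R,6S)-6-(tert-butyldimethylsilyloxy)-3,4-dihydroxy-4-[(Z)-heptadec-10-enyl]cyclohexan-1-one (both C3 epimers, which converge) | CCCCCC/C=C\CCCCCCCCC[C@]1(O)C(O)CC(=O)[C@@H](O[Si](C)(C)C(C)(C)C)C1 | intermediate (not isolated)
20 | (4R,6S)-6-(tert-butyldimethylsilyloxy)-4-hydroxy-4-[(Z)-heptadec-10-enyl]-3-(methylsulfonyloxy)cyclohexan-1-one (both C3 epimers) | CCCCCC/C=C\CCCCCCCCC[C@]1(O)C(OS(C)(=O)=O)CC(=O)[C@@H](O[Si](C)(C)C(C)(C)C)C1 | intermediate (not isolated)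
21 | (4R,6S)-6-(tert-butyldimethylsilyloxy)-4-hydroxy-4-[(Z)-heptadec-10-enyl]cyclohex-2-en-1-one | CCCCCC/C=C\CCCCCCCCC[C@]1(O)C=CC(=O)[C@@H](O[Si](C)(C)C(C)(C)C)C1 | intermediate
22 | (4R,6S)-4,6-dihydroxy-4-[(Z)-heptadec-10-enyl]cyclohex-2-en-1-one | CCCCCC/C=C\CCCCCCCCC[C@]1(O)C=CC(=O)[C@@H](O)C1 | target

**Step count and risks**

Total step count: 13. Longest linear sequence: 10 steps (steps 1–3 and 7–13; the chain arm, steps 4–6 and 7–13, is equally long).

Steps most likely to fail:

1. Step 12 (key step). The mercury catalyst may be held back by reversible oxymercuration of the chain alkene, or the sequence may stall at the open keto aldehyde. A mercury-free fallback sets out from enol ether 17. Brønsted-acid hydrolysis of the enol ether (dilute HCl, THF/H2O, 0 °C) should give the open 1,5-keto aldehyde (2R,4S)-4-(tert-butyldimethylsilyloxy)-2-hydroxy-2-[(Z)-heptadec-10-enyl]-5-oxohexanal F1. An enamine-mediated intramolecular aldol of its methyl ketone onto the non-enolisable aldehyde (pyrrolidinium acetate or L-proline, DMSO, rt) should then close the ring. The fallback comes back to the route at aldol 19, which is dehydrated with MsCl and Et3N as in step 12.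

2. Step 7. The long-chain Grignard reagent may enolise or reduce the ketone, or the facial selectivity may be poor. The fallback sets out from ketone 5 and forms the C2–C1' bond with a small ylide. Corey–Chaykovsky methylene transfer with dimethylsulfonium methylide (trimethylsulfonium iodide, n-BuLi, THF, −10 °C) adds kinetically along the axial trajectory. It should give the spiro-epoxide methyl 2,2'-anhydro-4,6-O-benzylidene-3-deoxy-2-C-(hydroxymethyl)-α-D-ribo-hexopyranoside F2, with the methylene axial and the oxygen equatorial. Commercial palmitoleyl alcohol, (Z)-hexadec-9-en-1-ol, is converted with CBr4 and PPh3 into (Z)-1-bromohexadec-9-ene F3 and then with Mg into (Z)-hexadec-9-enylmagnesium bromide F4. Opening of F2 at its methylene carbon with F4 (CuI cat., THF, −30 °C) should give the same tertiary alcohol, and the fallback comes back to the route at 13.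

3. Step 9. Free iodine may scramble the Z-alkene of the chain, or O4 may be activated alongside O6. The fallback sets out from triol 14. Selective sulfonylation of the primary hydroxyl (TsCl, pyridine, 0 °C) should give methyl 3-deoxy-2-C-[(Z)-heptadec-10-enyl]-6-O-tosyl-α-D-ribo-hexopyranoside F5. Finkelstein displacement (NaI, butanone, reflux) then introduces iodide without elemental iodine, and the fallback comes back to the route at 15.

**Further compounds**

F1 | step 12 | (2R,4S)-4-(tert-butyldimethylsilyloxy)-2-hydroxy-2-[(Z)-heptadec-10-enyl]-5-oxohexanal | O=C[C@@](O)(CCCCCCCCC/C=C\CCCCCC)C[C@H](O[Si](C)(C)C(C)(C)C)C(C)=O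
F2 | step 7 | methyl 2,2'-anhydro-4,6-O-benzylidene-3-deoxy-2-C-(hydroxymethyl)-α-D-ribo-hexopyranoside (spiro-oxirane, methylene axial) | CO[C@H]1O[C@@H]2CO[C@@H](c3ccccc3)O[C@H]2C[C@]14CO4
F3 | step 7 | (Z)-1-bromohexadec-9-ene | CCCCCC/C=C\CCCCCCCCBr
F4 | step 7 | (Z)-hexadec-9-enylmagnesium bromide | CCCCCC/C=C\CCCCCCCC[Mg]Br
F5 | step 9 | methyl 3-deoxy-2-C-[(Z)-heptadec-10-enyl]-6-O-tosyl-α-D-ribo-hexopyranoside | CO[C@H]1O[C@H](COS(=O)(=O)c2ccc(C)cc2)[C@@H](O)C[C@]1(O)CCCCCCCCC/C=C\CCCCCC
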